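**Plan**
- Cuts: the MOM acetal on the 2'-oxygen comes off last; before it the O1–C8a bond of ring C is cut, then the C3–C4 bond of the open 1,3-diketone, then the C4–C4a and C8–O bonds of the ring A benzoate.
- Forward order: 2,6-dimethoxyphenol is dressed as ring A (benzyl ether, two bromines, one exchanged for the ester carbon and the other for methoxy), a Claisen condensation joins it to the ring B methyl ketone at C3–C4, and ring C is closed last at O1–C8a.
- Enabling feature: the free hydroxyl on C6 of ring A lies para to C8a, which still carries hydrogen in the open diketone; anodic two-electron oxidation of this phenol makes C8a electrophilic towards the oxygen on C2.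
- Stereochemistry: the target has no stereocentre, so no stereocontrol is needed.

Key step: step 8

Remark: flavone numbering (O1, C2, C3, C4, C4a, C5 to C8, C8a, ring B primed) is used for the open-chain compounds as well. It is assumed that the central benzyloxy group of 2 is twisted out of conjugation, as in other 1,2,3-trioxygenated benzenes, so that its para position (the future C8a) stays unbrominated.

**Step 1**
Reactants: 1 2,6-dimethoxyphenol
Product: 2 2-(benzyloxy)-1,3-dimethoxybenzene
Conditions: BnBr, K2CO3, DMF, 60 °C
Reagents that add atoms: benzyl bromide, BrCc1ccccc1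
Why: Williamson etherification of the acidic phenol masks the oxygen that becomes the C6 hydroxyl, so that the later bromination is steered by the two methoxy groups and not by a free phenol.

**Step 2**
Reactants: 2 2-(benzyloxy)-1,3-dimethoxybenzene
Product: 3 3-(benzyloxy)-1,5-dibromo-2,4-dimethoxybenzene
Conditions: NBS (2.1 equiv), MeCN, 0 °C to rt
Reagents that add atoms: N-bromosuccinimide, O=C1CCC(=O)N1Br
Why: Electrophilic aromatic bromination should occur twice at the positions ortho to one methoxy group and para to the other, giving the symmetric dibromide and leaving the hydrogen between the two bromines (the future C8a–H) untouched.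

**Step 3**
Reactants: 3 3-(benzyloxy)-1,5-dibromo-2,4-dimethoxybenzene; 4 methyl chloroformate
Product: 6 methyl 3-(benzyloxy)-5-bromo-2,4-dimethoxybenzoate, via aryllithium 5 (not isolated)
Conditions: n-BuLi (1.0 equiv), THF, −78 °C; then cannulation into 4 (3 equiv), THF, −78 °C to rt
Reagents that add atoms: methyl chloroformate, COC(=O)Cl
Why: Bromine–lithium exchange with one equivalent of n-BuLi differentiates the two equivalent bromides, because the electron-rich monolithio arene resists a second exchange, and inverse addition to excess chloroformate should give the ester by acylation without diaryl ketone formation.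

**Step 4**
Reactants: 6 methyl 3-(benzyloxy)-5-bromo-2,4-dimethoxybenzoate
Product: 7 methyl 3-(benzyloxy)-2,4,5-trimethoxybenzoate
Conditions: NaOMe (4 equiv), CuBr (0.2 equiv), MeOH/DMF, 90 °C
Reagents that add atoms: sodium methoxide, C[O-].[Na+]
Why: Ullmann-type CuBr-catalysed methoxylation of the aryl bromide installs the future C8 methoxy group, and methoxide can only exchange the methyl ester with itself while the benzyl ether is inert.

**Step 5**
Reactants: 8 1-(2-hydroxy-6-methoxyphenyl)ethanone
Product: 9 1-[2-methoxy-6-(methoxymethoxy)phenyl]ethanone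
Conditions: NaH (1.1 equiv), MOMCl, DMF, 0 °C to rt
Reagents that add atoms: chloromethyl methyl ether, COCCl
Why: O-alkylation of the sodium phenoxide (Williamson type) caps the ring B hydroxyl as a base-stable acetal, and limiting the base to the phenol avoids enolisation of the methyl ketone.

**Step 6**
Reactants: 9 1-[2-methoxy-6-(methoxymethoxy)phenyl]ethanone; 7 methyl 3-(benzyloxy)-2,4,5-trimethoxybenzoate
Product: 11 1-[3-(benzyloxy)-2,4,5-trimethoxyphenyl]-3-[2-methoxy-6-(methoxymethoxy)phenyl]propane-1,3-dione, via lithium enolate 10 (not isolated)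
Conditions: LiN(SiMe3)2 (2.5 equiv), THF, −78 °C; then 7, −78 °C to 50 °C; aq NH4Cl
Reagents that add atoms: none
Why: In this crossed Claisen condensation only the ketone can enolise, its carbonyl between two ortho substituents resists self-aldol, the benzoate has only one ortho substituent, and deprotonation of the diketone by the excess amide drives the C3–C4 bond formation forward.

**Step 7**
Reactants: 11 1-[3-(benzyloxy)-2,4,5-trimethoxyphenyl]-3-[2-methoxy-6-(methoxymethoxy)phenyl]propane-1,3-dione
Product: 12 1-(3-hydroxy-2,4,5-trimethoxyphenyl)-3-[2-methoxy-6-(methoxymethoxy)phenyl]propane-1,3-dione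
Conditions: H2 (1 atm), Pd/C, EtOAc, rt
Reagents that add atoms: none
Why: Hydrogenolysis of the benzyl aryl ether over Pd/C under neutral conditions should free the ring A phenol without touching the MOM acetal, the methyl ethers or the enolised diketone.

**Step 8**
Reactants: 12 1-(3-hydroxy-2,4,5-trimethoxyphenyl)-3-[2-methoxy-6-(methoxymethoxy)phenyl]propane-1,3-dione
Product: 14 6-hydroxy-5,7,8-trimethoxy-2-[2-methoxy-6-(methoxymethoxy)phenyl]-4H-chromen-4-one, via cyclohexadienone tautomer 13 (not isolated)
Conditions: graphite anode, Pt cathode, undivided cell, constant current 5 mA cm−2, ca. 2.1 F mol−1, Bu4NPF6 (0.1 M), 2,6-lutidine (1 equiv), HFIP, 0.02 M, rt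
Reagents that add atoms: none
Why: Proposed new method: the ring A phenol, flanked by two methoxy groups, is the most easily oxidised group, so the anode should remove two electrons and a proton from it and leave a phenoxonium ion whose charge is felt at C8a, the only hydrogen-bearing position para to that oxygen; the oxygen on C2 of the enolised diketone adds there to give dienone 13, which loses the C8a proton so that ring A re-aromatises with the C6 hydroxyl restored. The closest known reaction types are the anodic dehydrogenative lactonisation of biaryl-2-carboxylic acids, the oxidative cyclisation of 2-hydroxybenzophenones to xanthones and the para trapping of phenoxonium ions by oxygen nucleophiles in quinone monoketal formation. Ring C closes as a six-membered ring (O1, C2, C3, C4, C4a, C8a) by O-attack on C8a, a 6-endo closure with respect to the C4a–C8a bond, and the three-atom C2–C3–C4 tether cannot reach C5 or C7 in a ring of workable size. No stereocentre is formed. The step needs oxidation on ring A only, a stop after two electrons, and C–O bond formation at C8a in place of phenol dimerisation or solvent capture; the lower potential of the phenol compared with the ring B diether and the enol, the charge limit near 2 F per mole, high dilution, the poorly nucleophilic HFIP and the lutidine buffer (which also keeps anodic acid away from the MOM acetal) are meant to secure this.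

**Step 9**
Reactants: 14 6-hydroxy-5,7,8-trimethoxy-2-[2-methoxy-6-(methoxymethoxy)phenyl]-4H-chromen-4-one
Product: 15 6,2'-dihydroxy-5,7,8,6'-tetramethoxyflavone
Conditions: HCl (1.25 M in MeOH), rt to 40 °C
Reagents that add atoms: none
Why: Acid-catalysed acetal exchange with methanol removes the MOM group, while the aryl methyl ethers (including the C5 methoxy next to the carbonyl) and the pyranone are stable to dilute methanolic HCl.

**Compound list**
1 | 2,6-dimethoxyphenol | COc1cccc(OC)c1O | starting material
2 | 2-(benzyloxy)-1,3-dimethoxybenzene | COc1cccc(OC)c1OCc1ccccc1 | intermediate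
3 | 3-(benzyloxy)-1,5-dibromo-2,4-dimethoxybenzene | COc1c(Br)cc(Br)c(OC)c1OCc1ccccc1 | intermediate
4 | methyl chloroformate | COC(=O)Cl | starting material
5 | [3-(benzyloxy)-5-bromo-2,4-dimethoxyphenyl]lithium | [Li]c1cc(Br)c(OC)c(OCc2ccccc2)c1OC | intermediate (not isolated)
6 | methyl 3-(benzyloxy)-5-bromo-2,4-dimethoxybenzoate | COC(=O)c1cc(Br)c(OC)c(OCc2ccccc2)c1OC | intermediate
7 | methyl 3-(benzyloxy)-2,4,5-trimethoxybenzoate | COC(=O)c1cc(OC)c(OC)c(OCc2ccccc2)c1OC | intermediate
8 | 1-(2-hydroxy-6-methoxyphenyl)ethanone | CC(=O)c1c(O)cccc1OC | starting material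
9 | 1-[2-methoxy-6-(methoxymethoxy)phenyl]ethanone | CC(=O)c1c(OC)cccc1OCOC | intermediate
10 | lithium 1-[2-methoxy-6-(methoxymethoxy)phenyl]ethen-1-olate | [Li]OC(=C)c1c(OC)cccc1OCOC | intermediate (not isolated)
11 | 1-[3-(benzyloxy)-2,4,5-trimethoxyphenyl]-3-[2-methoxy-6-(methoxymethoxy)phenyl]propane-1,3-dione | COCOc1cccc(OC)c1C(=O)CC(=O)c1cc(OC)c(OC)c(OCc2ccccc2)c1OC | intermediate
12 | 1-(3-hydroxy-2,4,5-trimethoxyphenyl)-3-[2-methoxy-6-(methoxymethoxy)phenyl]propane-1,3-dione | COCOc1cccc(OC)c1C(=O)CC(=O)c1cc(OC)c(OC)c(O)c1OC | intermediate (key-step precursor)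
13 | 5,7,8-trimethoxy-2-[2-methoxy-6-(methoxymethoxy)phenyl]-8aH-chromene-4,6-dione | COCOc1cccc(OC)c1C1=CC(=O)C2=C(OC)C(=O)C(OC)=C(OC)C2O1 | intermediate (not isolated)
14 | 6-hydroxy-5,7,8-trimethoxy-2-[2-methoxy-6-(methoxymethoxy)phenyl]-4H-chromen-4-one | COCOc1cccc(OC)c1-c1cc(=O)c2c(OC)c(O)c(OC)c(OC)c2o1 | intermediate (key-step product)
15 | 6,2'-dihydroxy-5,7,8,6'-tetramethoxyflavone | COc1cccc(O)c1-c1cc(=O)c2c(OC)c(O)c(OC)c(OC)c2o1 | target

**Step count**
Total steps: 9. Longest linear sequence: 8 steps (steps 1 to 4 and 6 to 9, from 2,6-dimethoxyphenol); step 5 is the one-step side branch to the ring B ketone.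

**Steps most likely to fail**

Step 8. The product is itself a phenol carrying a para oxygen and may be oxidised further past the two-electron stage. Phenoxyl radicals may also couple with each other before the ring closes, or anodic acid may strip the MOM acetal before cyclisation and open the way to closure onto the ring B oxygen. The fallback uses known reactions and brings in the C8a oxygen first. It sets out from 12, which is oxidised at the free para position with (KSO3)2NO in buffered aqueous acetone (Teuber oxidation) to 2-{3-[2-methoxy-6-(methoxymethoxy)phenyl]-3-oxopropanoyl}-3,5,6-trimethoxycyclohexa-2,5-diene-1,4-dione F1. Reduction with Na2S2O4 in EtOAc/water should give 1-(2,5-dihydroxy-3,4,6-trimethoxyphenyl)-3-[2-methoxy-6-(methoxymethoxy)phenyl]propane-1,3-dione F2. Its hydroxyl ortho to the ketone is then closed onto the C2 carbonyl by classical cyclodehydration (catalytic p-toluenesulfonic acid, toluene, 60 °C, conditions under which the MOM acetal is expected to persist). The route is rejoined at 14.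

Step 6. The electron-rich, ortho-substituted benzoate may be acylated too slowly by the hindered enolate, so that proton transfer and return of both partners win over C–C bond formation. The fallback replaces the ester by an aldehyde and the Claisen condensation by aldol addition and oxidation. It sets out from 7, which is reduced with LiAlH4 in THF to [3-(benzyloxy)-2,4,5-trimethoxyphenyl]methanol F3 and oxidised with MnO2 in CH2Cl2 to 3-(benzyloxy)-2,4,5-trimethoxybenzaldehyde F4. Addition of enolate 10 (from 9 and LiN(SiMe3)2, THF, −78 °C) should give racemic 3-[3-(benzyloxy)-2,4,5-trimethoxyphenyl]-3-hydroxy-1-[2-methoxy-6-(methoxymethoxy)phenyl]propan-1-one F5. Oxidation with Dess–Martin periodinane returns to the route at 11.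

Step 4. At the temperature the CuBr-mediated substitution needs, reductive loss of bromine and cleavage of the methyl ester by methoxide may compete with C–O bond formation. The fallback introduces the oxygen through boron. It sets out from 6, which undergoes Miyaura borylation (B2pin2, Pd(dppf)Cl2, KOAc, dioxane, 90 °C) to methyl 3-(benzyloxy)-2,4-dimethoxy-5-(4,4,5,5-tetramethyl-1,3,2-dioxaborolan-2-yl)benzoate F6. Oxidation with H2O2 and NaHCO3 in THF/water should give methyl 3-(benzyloxy)-5-hydroxy-2,4-dimethoxybenzoate F7, and O-methylation (MeI, K2CO3, DMF) returns to the route at 7.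

**Further compounds**
F1 | step 8 | 2-{3-[2-methoxy-6-(methoxymethoxy)phenyl]-3-oxopropanoyl}-3,5,6-trimethoxycyclohexa-2,5-diene-1,4-dione | COCOc1cccc(OC)c1C(=O)CC(=O)C1=C(OC)C(=O)C(OC)=C(OC)C1=O
F2 | step 8 | 1-(2,5-dihydroxy-3,4,6-trimethoxyphenyl)-3-[2-methoxy-6-(methoxymethoxy)phenyl]propane-1,3-dione | COCOc1cccc(OC)c1C(=O)CC(=O)c1c(O)c(OC)c(OC)c(O)c1OC
F3 | step 6 | [3-(benzyloxy)-2,4,5-trimethoxyphenyl]methanol | OCc1cc(OC)c(OC)c(OCc2ccccc2)c1OC
F4 | step 6 | 3-(benzyloxy)-2,4,5-trimethoxybenzaldehyde | O=Cc1cc(OC)c(OC)c(OCc2ccccc2)c1OC
F5 | step 6 | 3-[3-(benzyloxy)-2,4,5-trimethoxyphenyl]-3-hydroxy-1-[2-methoxy-6-(methoxymethoxy)phenyl]propan-1-one (racemic) | COCOc1cccc(OC)c1C(=O)CC(O)c1cc(OC)c(OC)c(OCc2ccccc2)c1OC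
F6 | step 4 | methyl 3-(benzyloxy)-2,4-dimethoxy-5-(4,4,5,5-tetramethyl-1,3,2-dioxaborolan-2-yl)benzoate | COC(=O)c1cc(B2OC(C)(C)C(C)(C)O2)c(OC)c(OCc2ccccc2)c1OC
F7 | step 4 | methyl 3-(benzyloxy)-5-hydroxy-2,4-dimethoxybenzoate | COC(=O)c1cc(O)c(OC)c(OCc2ccccc2)c1OC
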